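**Retrosynthetic overview**
1. The cyclohexenone is made last from an acyclic (Z)-1,5-dien-3-one in one Lewis-acid cascade: cation–olefin cyclisation onto the activated enone, suprafacial 1,2-H shift, then anti 1,2-shift of the side chain (the biogenetic friedo-type cascade, run at the enone oxidation level so the ring enone is regenerated directly and C4/C5 are set together).
2. Because the two shifts are anti, a methyl shift would give the cis-dimethyl (4-epi) series; the trans 4-Me/5-Me pattern needs the chain to migrate, so the chain sits cis to C=O on the enone β-carbon and the nucleophilic alkene is a tiglyl group.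
3. Dienone ⇐ (Z)-enal + tiglylbarium; (Z)-trisubstituted alkene ⇐ B-alkyl Suzuki coupling of a diene-derived borane with (Z)-3-iodobut-2-en-1-ol; diene ⇐ dendrolasin by terminal allylic oxidation and methylenation.
4. Butenolide ⇐ 3-alkylfuran by singlet-oxygen oxidation and reduction (the furan-to-butenolide oxidation assumed for sponge terpenoids); dendrolasin ⇐ geranyl chloride + 3-furylmethyl Grignard.
5. Ring order: the furan ring is bought and turned into the butenolide (step 10); the carbocycle is formed last (step 12).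

Assumption: ring positions use cyclohexenone numbering (C1 = C=O, C3 = C–Me alkene carbon, C4 = quaternary, C5 = CHMe); the SMILES is read as (4R,5R) with 4-Me and 5-Me trans, i.e. 5-Me cis to the side chain.

**Step 1**
Reactants: 1 furan-3-ylmethanol
Product: 2 3-(chloromethyl)furan
Conditions: SOCl2, pyridine, Et2O, 0 °C
Reagents that add atoms: thionyl chloride, O=S(Cl)Cl
Why: Chlorodehydroxylation of a primary alcohol through its chlorosulfite, with pyridine taking up the HCl that the furan would not tolerate.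

**Step 2**
Reactants: 2 3-(chloromethyl)furan; 3 geranyl chloride
Product: 5 dendrolasin, via furylmethylmagnesium chloride 4 (not isolated)
Conditions: Mg, THF, 0 °C → rt; then 3, Li2CuCl4 (3 mol %), THF, 0 °C
Reagents that add atoms: none
Why: Grignard formation followed by Kochi-type copper-catalysed SN2 coupling with a primary allylic chloride (the known dendrolasin synthesis), which keeps the E alkene of the geranyl unit.

**Step 3**
Reactants: 5 dendrolasin
Product: 7 (2E,6E)-9-(furan-3-yl)-2,6-dimethylnona-2,6-dienal, via terminal E-allylic alcohol 6 (not isolated)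
Conditions: SeO2 (0.5 equiv), t-BuOOH, salicylic acid (cat.), CH2Cl2, rt; then MnO2, hexane, rt
Reagents that add atoms: selenium dioxide, O=[Se]=O; tert-butyl hydroperoxide, CC(C)(C)OO (terminal oxidant that re-forms it)
Why: Sharpless–Umbreit allylic oxidation (ene reaction then [2,3]-shift) attacks the E-methyl of the terminal isopropylidene, which fixes the 2E geometry, and MnO2 takes the allylic alcohol on to the enal.

**Step 4**
Reactants: 7 (2E,6E)-9-(furan-3-yl)-2,6-dimethylnona-2,6-dienal
Product: 8 3-[(3E,7E)-4,8-dimethyldeca-3,7,9-trien-1-yl]furan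
Conditions: Ph3PCH3Br, KOt-Bu, THF, 0 °C
Reagents that add atoms: methyltriphenylphosphonium bromide, C[P+](c1ccccc1)(c1ccccc1)c1ccccc1.[Br-]
Why: Wittig methylenation of an enal gives the terminal 1,3-diene without touching the existing alkenes; no stereocentre is formed.

**Step 5**
Reactants: 9 but-2-yn-1-ol
Product: 11 (2Z)-3-iodobut-2-en-1-ol, via cyclic Z-alkenylaluminate 10 (not isolated)
Conditions: NaAlH2(OCH2CH2OMe)2, THF, 0 °C → rt; then I2, −78 °C
Reagents that add atoms: iodine, II
Why: Hydroxyl-directed trans-hydroalumination of the propargylic alcohol gives the cyclic alkenylaluminate, and iodinolysis with retention gives the Z iodide.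

**Step 6**
Reactants: 8 3-[(3E,7E)-4,8-dimethyldeca-3,7,9-trien-1-yl]furan; 11 (2Z)-3-iodobut-2-en-1-ol
Product: 13 (2Z,6E,10E)-13-(furan-3-yl)-3,6,10-trimethyltrideca-2,6,10-trien-1-ol, via B-alkyl-9-BBN 12 (not isolated)
Conditions: 9-BBN-H, THF, 0 °C → rt; then 11, PdCl2(dppf) (5 mol %; dppf = 1,1'-bis(diphenylphosphino)ferrocene), AsPh3, Cs2CO3, DMF–H2O, rt
Reagents that add atoms: none
Why: 9-BBN hydroborates only the monosubstituted terminus of the diene, and the B-alkyl Suzuki–Miyaura coupling goes with retention at the alkenyl iodide, so the new trisubstituted alkene is Z (chain cis to the CH2OH carbon).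

**Step 7**
Reactants: 13 (2Z,6E,10E)-13-(furan-3-yl)-3,6,10-trimethyltrideca-2,6,10-trien-1-ol
Product: 14 (2Z,6E,10E)-13-(furan-3-yl)-3,6,10-trimethyltrideca-2,6,10-trienal
Conditions: MnO2, CH2Cl2, rt
Reagents that add atoms: none
Why: Neutral heterogeneous MnO2 oxidation of the allylic alcohol gives the neral-type Z enal without Z/E isomerisation.

**Step 8**
Reactants: 15 (2E)-2-methylbut-2-en-1-ol (tiglyl alcohol)
Product: 16 (2E)-1-chloro-2-methylbut-2-ene (tiglyl chloride)
Conditions: PPh3, (Cl3C)2CO, 0 °C → rt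
Reagents that add atoms: hexachloroacetone, O=C(C(Cl)(Cl)Cl)C(Cl)(Cl)Cl
Why: Magid chlorination (Appel-type SN2 on the alkoxyphosphonium salt) converts allylic alcohols to chlorides without allylic transposition or loss of E geometry.

**Step 9**
Reactants: 14 (2Z,6E,10E)-13-(furan-3-yl)-3,6,10-trimethyltrideca-2,6,10-trienal; 16 (2E)-1-chloro-2-methylbut-2-ene
Product: 18 (2E,6Z,10E,14E)-17-(furan-3-yl)-3,7,10,14-tetramethylheptadeca-2,6,10,14-tetraen-5-ol (racemic at C5), via tiglylbarium chloride 17 (not isolated)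
Conditions: BaI2, lithium biphenylide (LiC12H10), THF, rt; 16, −78 °C; then 14, −78 °C
Reagents that add atoms: none
Why: Yamamoto allylbarium addition is α-selective (bond at the CH2 terminus) with retention of the allyl E geometry and adds 1,2 to the enal; the new carbinol centre is formed racemic and is removed in step 11.

**Step 10**
Reactants: 18 (2E,6Z,10E,14E)-17-(furan-3-yl)-3,7,10,14-tetramethylheptadeca-2,6,10,14-tetraen-5-ol
Product: 21 4-[(3E,7E,11Z,15E)-13-hydroxy-4,8,11,15-tetramethylheptadeca-3,7,11,15-tetraen-1-yl]furan-2(5H)-one, via furan endoperoxide 19 (not isolated), via hydroxybutenolide 20 (not isolated)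
Conditions: O2, hν, rose bengal (cat.), i-Pr2NEt, CH2Cl2, −78 °C; then NaBH4, EtOH, 0 °C; 1 M HCl work-up
Reagents that add atoms: oxygen, O=O
Why: Singlet oxygen adds [4+2] to the furan much faster than it undergoes the ene reaction with trisubstituted alkenes; base-induced Kornblum–DeLaMare opening (Kernan–Faulkner conditions) gives the 4-alkyl-5-hydroxybutenolide regioselectively, and NaBH4 reduction of its open aldehyde form followed by relactonisation gives the β-substituted butenolide.

**Step 11**
Reactants: 21 4-[(3E,7E,11Z,15E)-13-hydroxy-4,8,11,15-tetramethylheptadeca-3,7,11,15-tetraen-1-yl]furan-2(5H)-one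
Product: 22 4-[(3E,7E,11Z,15E)-4,8,11,15-tetramethyl-13-oxoheptadeca-3,7,11,15-tetraen-1-yl]furan-2(5H)-one
Conditions: Dess–Martin periodinane, NaHCO3, CH2Cl2, 0 °C
Reagents that add atoms: none
Why: Buffered Dess–Martin oxidation is neutral, so the β,γ-alkene is not moved into conjugation and the Z enone is not isomerised.

**Step 12**
Reactants: 22 4-[(3E,7E,11Z,15E)-4,8,11,15-tetramethyl-13-oxoheptadeca-3,7,11,15-tetraen-1-yl]furan-2(5H)-one
Product: 23 cyclolinteinone, 4-[(3E,7E)-4,8-dimethyl-10-[(1R,6R)-1,2,6-trimethyl-4-oxocyclohex-2-en-1-yl]deca-3,7-dien-1-yl]furan-2(5H)-one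
Conditions: (S)-3,3-diphenyl-1-(o-tolyl)tetrahydro-1H,3H-pyrrolo[1,2-c][1,3,2]oxazaborole (0.5 equiv), AlBr3 (0.4 equiv), CH2Cl2, −78 → −40 °C
Reagents that add atoms: none
Why: Proposed new method: an enantioselective version of Snider's MeAlCl2-promoted enone–alkene cyclisation with two 1,2-shifts (closest known reaction; chiral activation as in Corey's oxazaborolidinium catalysis of enones), in which the boron-bound enone is attacked on the Si face of its β-carbon (future C3) by the Re face of the CH terminus of the E alkene (future C4) through a chair-like six-membered transition state to give a tertiary cation at future C5 paired with the boron enolate; there the C4–H is axial and, because the enone is Z, antiperiplanar to the chain on C3 while the C3 methyl is equatorial, so a suprafacial 1,2-hydride shift C4→C5 fixes C5 and the anti 1,2-shift of the chain C3→C4 fixes C4 with its methyl cis to the new C5–H (trans to the C5 methyl), regenerating the enone in the ring and freeing the catalyst.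

**Compound list**
1 | furan-3-ylmethanol | OCc1ccoc1 | starting material
2 | 3-(chloromethyl)furan | ClCc1ccoc1 | intermediate
3 | geranyl chloride, (2E)-1-chloro-3,7-dimethylocta-2,6-diene | ClC/C=C(C)/CCC=C(C)C | starting material
4 | (furan-3-ylmethyl)magnesium chloride | Cl[Mg]Cc1ccoc1 | intermediate
5 | dendrolasin, 3-[(3E)-4,8-dimethylnona-3,7-dien-1-yl]furan | CC(C)=CCC/C(C)=C/CCc1ccoc1 | intermediate
6 | (2E,6E)-9-(furan-3-yl)-2,6-dimethylnona-2,6-dien-1-ol | OC/C(C)=C/CC/C(C)=C/CCc1ccoc1 | intermediate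
7 | (2E,6E)-9-(furan-3-yl)-2,6-dimethylnona-2,6-dienal | O=C/C(C)=C/CC/C(C)=C/CCc1ccoc1 | intermediate
8 | 3-[(3E,7E)-4,8-dimethyldeca-3,7,9-trien-1-yl]furan | C=C/C(C)=C/CC/C(C)=C/CCc1ccoc1 | intermediate
9 | but-2-yn-1-ol | CC#CCO | starting material
10 | sodium 2,2-bis(2-methoxyethoxy)-3-methyl-2,5-dihydro-1,2-oxaaluminol-2-uide (cyclic Z-alkenylaluminate) | [Na+].CC1=CCO[Al-]1(OCCOC)OCCOC | intermediate
11 | (2Z)-3-iodobut-2-en-1-ol | C/C(I)=C/CO | intermediate
12 | 9-[(3E,7E)-10-(furan-3-yl)-3,7-dimethyldeca-3,7-dien-1-yl]-9-borabicyclo[3.3.1]nonane | C(C/C(C)=C/CC/C(C)=C/CCc1ccoc1)B1C2CCCC1CCC2 | intermediate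
13 | (2Z,6E,10E)-13-(furan-3-yl)-3,6,10-trimethyltrideca-2,6,10-trien-1-ol | OC/C=C(C)\CC/C(C)=C/CC/C(C)=C/CCc1ccoc1 | intermediate
14 | (2Z,6E,10E)-13-(furan-3-yl)-3,6,10-trimethyltrideca-2,6,10-trienal | O=C/C=C(C)\CC/C(C)=C/CC/C(C)=C/CCc1ccoc1 | intermediate
15 | (2E)-2-methylbut-2-en-1-ol (tiglyl alcohol) | C/C=C(C)/CO | starting material
16 | (2E)-1-chloro-2-methylbut-2-ene (tiglyl chloride) | C/C=C(C)/CCl | intermediate
17 | [(2E)-2-methylbut-2-en-1-yl]barium chloride | C/C=C(C)/C[Ba]Cl | intermediate
18 | (2E,6Z,10E,14E)-17-(furan-3-yl)-3,7,10,14-tetramethylheptadeca-2,6,10,14-tetraen-5-ol, racemic at C5 | C/C=C(C)/CC(O)/C=C(C)\CC/C(C)=C/CC/C(C)=C/CCc1ccoc1 | intermediate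
19 | furan endoperoxide of 18 (5-alkyl-2,3,7-trioxabicyclo[2.2.1]hept-5-ene) | C/C=C(C)/CC(O)/C=C(C)\CC/C(C)=C/CC/C(C)=C/CCC1=CC2OOC1O2 | intermediate
20 | 5-hydroxy-4-[(3E,7E,11Z,15E)-13-hydroxy-4,8,11,15-tetramethylheptadeca-3,7,11,15-tetraen-1-yl]furan-2(5H)-one | C/C=C(C)/CC(O)/C=C(C)\CC/C(C)=C/CC/C(C)=C/CCC1=CC(=O)OC1O | intermediate
21 | 4-[(3E,7E,11Z,15E)-13-hydroxy-4,8,11,15-tetramethylheptadeca-3,7,11,15-tetraen-1-yl]furan-2(5H)-one | C/C=C(C)/CC(O)/C=C(C)\CC/C(C)=C/CC/C(C)=C/CCC1=CC(=O)OC1 | intermediate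
22 | 4-[(3E,7E,11Z,15E)-4,8,11,15-tetramethyl-13-oxoheptadeca-3,7,11,15-tetraen-1-yl]furan-2(5H)-one | C/C=C(C)/CC(=O)/C=C(C)\CC/C(C)=C/CC/C(C)=C/CCC1=CC(=O)OC1 | intermediate
23 | cyclolinteinone | CC1=CC(=O)C[C@@H](C)[C@@]1(C)CC/C(C)=C/CC/C(C)=C/CCC1=CC(=O)OC1 | target

**Step count and risks**
Total steps: 12. Longest linear sequence: 10 (steps 1, 2, 3, 4, 6, 7, 9, 10, 11, 12).

Most likely to fail:

- **Step 12.** The asymmetric cascade has no direct precedent and the sense of induction of the (S)-catalyst is not established. Any Z→E leakage of the enone would make the methyl migrate instead of the chain. The remote alkenes could trap the cation, or the dienone could slip into conjugation. Fallback: set out from 22 and run the cyclisation under Snider's achiral stoichiometric conditions (MeAlCl2, 2.2 equiv, CH2Cl2, −78 → 0 °C) to racemic cyclolinteinone F1. Reduce it with catecholborane and (S)-2-methyl-CBS-oxazaborolidine (toluene, −78 °C), which gives the 1R carbinol from both enantiomers. Separate the diastereomers (1R,4R,5R)-allylic alcohol F2 and (1R,4S,5S)-allylic alcohol F3 on silica, and oxidise F2 with MnO2 to come back at 23.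

- **Step 10.** The furan has to outcompete four trisubstituted alkenes for singlet oxygen. Fallback: from 18, iridium-catalysed C–H borylation ([Ir(OMe)(cod)]2, 4,4'-di-tert-butyl-2,2'-bipyridine, B2pin2, hexane, 25 °C) goes to the furan α-position remote from the alkyl group and leaves the alkenes alone, giving furyl boronate F4. Oxidation with NaBO3·4H2O (THF–H2O) gives the 2-hydroxyfuran, which tautomerises to the butenolide and comes back at 21.

- **Step 9.** The α-selectivity and the handling of the allylbarium are the concern. Fallback: from 14, transfer the tiglyl group by 2-oxonia-Cope rearrangement instead of by an allylmetal. The branched donor 2,3,4-trimethylpent-4-en-2-ol F5 (from acetone and tiglylmagnesium chloride, γ-attack) and 14 with Sn(OTf)2 (10 mol %) in CH2Cl2 at 0 °C give the linear E adduct and acetone, coming back at 18.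

**Further compounds**
F1 | step 12 | racemic cyclolinteinone (both enantiomers) | CC1=CC(=O)C[C@@H](C)[C@@]1(C)CC/C(C)=C/CC/C(C)=C/CCC1=CC(=O)OC1.CC1=CC(=O)C[C@H](C)[C@]1(C)CC/C(C)=C/CC/C(C)=C/CCC1=CC(=O)OC1
F2 | step 12 | 4-[(3E,7E)-10-[(1R,4R,6R)-4-hydroxy-1,2,6-trimethylcyclohex-2-en-1-yl]-4,8-dimethyldeca-3,7-dien-1-yl]furan-2(5H)-one, the (1R,4R,5R)-allylic alcohol in cyclohexenol numbering | CC1=C[C@H](O)C[C@@H](C)[C@@]1(C)CC/C(C)=C/CC/C(C)=C/CCC1=CC(=O)OC1
F3 | step 12 | the (1R,4S,5S)-allylic alcohol in cyclohexenol numbering, diastereomer of F2 from the unwanted enantiomer | CC1=C[C@H](O)C[C@H](C)[C@]1(C)CC/C(C)=C/CC/C(C)=C/CCC1=CC(=O)OC1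
F4 | step 10 | (2E,6Z,10E,14E)-3,7,10,14-tetramethyl-17-[5-(4,4,5,5-tetramethyl-1,3,2-dioxaborolan-2-yl)furan-3-yl]heptadeca-2,6,10,14-tetraen-5-ol | C/C=C(C)/CC(O)/C=C(C)\CC/C(C)=C/CC/C(C)=C/CCc1cc(B2OC(C)(C)C(C)(C)O2)oc1
F5 | step 9 | 2,3,4-trimethylpent-4-en-2-ol | CC(=C)C(C)C(C)(C)O
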